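**Plan**
Numbering: ring A has C1 (CH2OH), C2 (CH2 to ring B), C3 and C4 (OH), C5 (Br) and C6 (H). Ring B is the 3-bromo-4-hydroxyphenyl group.
Retrosynthesis: the C5–Br bond, the ring B phenol (masked as OCH3) and the oxidation levels of both benzylic carbons are adjusted first, which leads back to a 3-arylphthalide. Its C1–C(carbonyl) and C2–C(bridge) bonds are then cut together.
Enabling feature: the two carbon substituents sit on neighbouring C1 and C2, directly beside the C3 oxygen of ring A. A 3-oxygenated C1–C2 aryne leaves exactly this pattern when it takes a nucleophile at C1 and an electrophile at C2.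
Forward: pyrogallol supplies ring A. A dioxole ring masks the C3 and C4 oxygens, and the third oxygen becomes the triflate of an ortho-silylaryl triflate. The aryne, an isocyanide and the ring B aldehyde are then joined with closure of a five-membered iminolactone ring.
That ring is hydrolysed to the lactone and opened reductively. C5 bromination, O-demethylation and reduction of the acid finish the synthesis.
Stereochemistry: the target is achiral. The one stereocentre on the way (the bridge carbon) forms racemic in the key step and vanishes when it becomes CH2.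

Key step: step 5

Remark: the C=N bond of the key-step product is drawn Z (tert-butyl on the side of the ring oxygen), the less crowded geometry. This has no consequence, because the imine is hydrolysed in the following step.

**Step 1**
Reactants: 1 pyrogallol (benzene-1,2,3-triol)
Product: 2 2,2-dimethyl-1,3-benzodioxol-4-ol
Conditions: Me2C(OMe)2, p-TsOH (cat.), toluene, reflux, MeOH distilled off
Reagents that add atoms: 2,2-dimethoxypropane, COC(C)(C)OC
Why: In this acid-catalysed transketalisation either vicinal pair of hydroxyls of the symmetric triol gives the same five-membered dioxole, and removing methanol drives the equilibrium and leaves one free phenol.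

**Step 2**
Reactants: 2 2,2-dimethyl-1,3-benzodioxol-4-ol
Product: 3 2,2-dimethyl-1,3-benzodioxol-4-yl N-isopropylcarbamate
Conditions: i-PrNCO, Et3N (cat.), CH2Cl2, rt
Reagents that add atoms: isopropyl isocyanate, CC(C)N=C=O
Why: Amine-catalysed addition of the phenol to an isocyanate (carbamoylation) installs a strong ortho-directing group whose N–H later allows removal under mild base.

**Step 3**
Reactants: 3 2,2-dimethyl-1,3-benzodioxol-4-yl N-isopropylcarbamate
Product: 7 2,2-dimethyl-5-(trimethylsilyl)-1,3-benzodioxol-4-yl N-isopropylcarbamate, via N-TBS carbamate 4 (not isolated), via 5-lithio N-TBS carbamate 5 (not isolated), via 5-TMS N-TBS carbamate 6 (not isolated)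
Conditions: TBSOTf, TMEDA, Et2O, 0 °C to rt; n-BuLi (2 equiv), TMEDA, −78 °C; TMSCl, −78 °C to rt; aq. NaHSO4
Reagents that add atoms: chlorotrimethylsilane, C[Si](C)(C)Cl (stays in 7); tert-butyldimethylsilyl triflate, CC(C)(C)[Si](C)(C)OS(=O)(=O)C(F)(F)F (its silyl group is carried only by 4 to 6); n-butyllithium, [Li]CCCC (its lithium is carried only by 5)
Why: In this directed ortho-metalation transient N-silylation masks the N–H, the carbamate carbonyl guides n-BuLi to benzodioxole C5 (the only free ortho position, since the other ortho carbon is the ring-fusion carbon), TMSCl traps the aryllithium, and the acidic work-up strips the labile N-silyl group.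

**Step 4**
Reactants: 7 2,2-dimethyl-5-(trimethylsilyl)-1,3-benzodioxol-4-yl N-isopropylcarbamate
Product: 9 2,2-dimethyl-5-(trimethylsilyl)-1,3-benzodioxol-4-yl trifluoromethanesulfonate, via ortho-silylphenol 8 (not isolated)
Conditions: DBU, Et2NH, MeCN, 40 °C; then PhNTf2, rt
Reagents that add atoms: N-phenylbis(trifluoromethanesulfonimide), O=S(=O)(N(c1ccccc1)S(=O)(=O)C(F)(F)F)C(F)(F)F
Why: DBU deprotonates the carbamate N–H and triggers E1cB loss of isopropyl isocyanate, Et2NH scavenges the isocyanate, and the phenoxide is O-triflated in the same flask, which is a standard entry to ortho-silylaryl triflates that spares the C–Si bond and the ketal.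

**Step 5**
Reactants: 9 2,2-dimethyl-5-(trimethylsilyl)-1,3-benzodioxol-4-yl trifluoromethanesulfonate; 10 tert-butyl isocyanide; 11 3-bromo-4-methoxybenzaldehyde
Product: 15 racemic (Z)-N-tert-butyl-3-(3-bromo-4-methoxyphenyl)-4,5-(isopropylidenedioxy)-1,3-dihydroisobenzofuran-1-imine, via dioxole-fused aryne 12 (not isolated), via nitrilium aryl anion zwitterion 13 (not isolated), via nitrilium alkoxide zwitterion 14 (not isolated)
Conditions: KF, 18-crown-6, THF, 0 °C to rt (10 and 11 in excess over 9)
Reagents that add atoms: none
Why: Fluoride attacks the silicon of 9 and triflate departs to give aryne 12, the carbon of isocyanide 10 adds at C1 to form zwitterion 13, and its C2 carbanion adds to the carbonyl of 11 to give alkoxide 14. The alkoxide oxygen then closes on the nitrilium carbon in a 5-exo-dig mode, forming the five-membered iminolactone ring of 15, so the C1–C(imidate), C2–C(bridge) and one C–O bond arise in a single operation. The closest known reaction type is the three-component coupling of arynes, isocyanides and aldehydes to 1-iminoisobenzofurans, which is established for 3-alkoxyarynes with one sense of addition. The step needs regioselectivity, and the substrate supplies it: the electron-withdrawing C3 oxygen and the strain of the fused dioxole distort the triple bond in the same sense, making C1 the more linear and more electrophilic terminus and placing the developing charge at C2, where the adjacent C–O bond stabilises it inductively. Chemoselectivity rests on the isocyanide being the only good neutral carbon nucleophile present and on the non-enolisable aldehyde, used in excess, being the best electrophile for the aryl anion, while the aryl bromide of 11 is inert. The bridge carbon is the only new stereocentre and nothing controls it, so 15 forms as a racemate, which is harmless because this carbon becomes CH2 in step 7.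

**Step 6**
Reactants: 15 racemic (Z)-N-tert-butyl-3-(3-bromo-4-methoxyphenyl)-4,5-(isopropylidenedioxy)-1,3-dihydroisobenzofuran-1-imine
Product: 17 racemic 3-(3-bromo-4-methoxyphenyl)-4,5-dihydroxyisobenzofuran-1(3H)-one, via acetonide phthalide 16 (not isolated)
Conditions: TFA/H2O (4:1), 50 °C
Reagents that add atoms: water, O
Why: Cyclic imidate hydrolysis at low pH expels the amine from the N-protonated tetrahedral intermediate and so gives the lactone rather than the hydroxy amide, and the same aqueous acid then hydrolyses the catechol ketal while the methyl ether and aryl bromide are untouched.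

**Step 7**
Reactants: 17 racemic 3-(3-bromo-4-methoxyphenyl)-4,5-dihydroxyisobenzofuran-1(3H)-one
Product: 18 2-(3-bromo-4-methoxybenzyl)-3,4-dihydroxybenzoic acid
Conditions: Et3SiH (4 equiv), TFA, rt to 50 °C
Reagents that add atoms: none
Why: In this ionic hydrogenation TFA ionises the doubly benzylic lactone C–O bond to a diarylmethyl cation stabilised by the para methoxy group of ring B and the ortho C3 hydroxyl of ring A, and Et3SiH delivers hydride to it, which frees the acid, erases the stereocentre and, with the ketal already gone, avoids any competing reduction of a ketal-derived oxocarbenium ion to an isopropyl ether.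

**Step 8**
Reactants: 18 2-(3-bromo-4-methoxybenzyl)-3,4-dihydroxybenzoic acid
Product: 19 5-bromo-2-(3-bromo-4-methoxybenzyl)-3,4-dihydroxybenzoic acid
Conditions: Br2 (1.0 equiv), AcOH, 15 °C to rt
Reagents that add atoms: bromine, BrBr
Why: Electrophilic aromatic bromination should favour C5, which is ortho to the C4 hydroxyl, para to the C2 benzyl group and meta to the carboxyl, over C6 (ortho to the carboxyl) and over the one activated site of ring B (beside a methoxy group already flanked by bromine), the same preference that takes 3,4-dihydroxybenzoic acid derivatives to their 5-bromo compounds.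

**Step 9**
Reactants: 19 5-bromo-2-(3-bromo-4-methoxybenzyl)-3,4-dihydroxybenzoic acid
Product: 20 5-bromo-2-(3-bromo-4-hydroxybenzyl)-3,4-dihydroxybenzoic acid
Conditions: BBr3 (5 equiv), CH2Cl2, −78 °C to rt; H2O
Reagents that add atoms: none
Why: BBr3 cleavage of the aryl methyl ether is the standard final deprotection of bromophenols, and it is run at the carboxylic acid level because a benzylic alcohol would be converted to its bromide, whereas the aryl bromides, the diarylmethane and the carboxyl group survive.

**Step 10**
Reactants: 20 5-bromo-2-(3-bromo-4-hydroxybenzyl)-3,4-dihydroxybenzoic acid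
Product: 21 6-bromo-3-(3-bromo-4-hydroxybenzyl)-4-(hydroxymethyl)benzene-1,2-diol (target)
Conditions: BH3·THF (6 equiv), THF, 0 °C to rt; H2O, pH 6 phosphate buffer, no alcohol solvent
Reagents that add atoms: none
Why: Borane reduces the carboxylic acid through its acyloxyborane while the phenols only consume hydride as aryloxyboranes, which are far weaker donors than phenoxides, so the carboxyl stays reactive, the aryl bromides are inert, and the near-neutral alcohol-free work-up protects the para-hydroxybenzyl alcohol from solvolysis.

**Compound list**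
1 | pyrogallol (benzene-1,2,3-triol) | Oc1cccc(O)c1O | starting material
2 | 2,2-dimethyl-1,3-benzodioxol-4-ol | CC1(C)Oc2cccc(O)c2O1 | intermediate
3 | 2,2-dimethyl-1,3-benzodioxol-4-yl N-isopropylcarbamate | CC(C)NC(=O)Oc1cccc2OC(C)(C)Oc12 | intermediate
4 | 2,2-dimethyl-1,3-benzodioxol-4-yl N-(tert-butyldimethylsilyl)-N-isopropylcarbamate | CC(C)N(C(=O)Oc1cccc2OC(C)(C)Oc12)[Si](C)(C)C(C)(C)C | intermediate
5 | 5-lithio-2,2-dimethyl-1,3-benzodioxol-4-yl N-(tert-butyldimethylsilyl)-N-isopropylcarbamate | CC(C)N(C(=O)Oc1c([Li])ccc2OC(C)(C)Oc12)[Si](C)(C)C(C)(C)C | intermediate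
6 | 2,2-dimethyl-5-(trimethylsilyl)-1,3-benzodioxol-4-yl N-(tert-butyldimethylsilyl)-N-isopropylcarbamate | CC(C)N(C(=O)Oc1c([Si](C)(C)C)ccc2OC(C)(C)Oc12)[Si](C)(C)C(C)(C)C | intermediate
7 | 2,2-dimethyl-5-(trimethylsilyl)-1,3-benzodioxol-4-yl N-isopropylcarbamate | CC(C)NC(=O)Oc1c([Si](C)(C)C)ccc2OC(C)(C)Oc12 | intermediate
8 | 2,2-dimethyl-5-(trimethylsilyl)-1,3-benzodioxol-4-ol | CC1(C)Oc2ccc([Si](C)(C)C)c(O)c2O1 | intermediate
9 | 2,2-dimethyl-5-(trimethylsilyl)-1,3-benzodioxol-4-yl trifluoromethanesulfonate | CC1(C)Oc2ccc([Si](C)(C)C)c(OS(=O)(=O)C(F)(F)F)c2O1 | intermediate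
10 | tert-butyl isocyanide | CC(C)(C)[N+]#[C-] | starting material
11 | 3-bromo-4-methoxybenzaldehyde | COc1ccc(C=O)cc1Br | starting material
12 | 4,5-didehydro-2,2-dimethyl-1,3-benzodioxole (aryne) | CC1(C)OC2=C(O1)C#CC=C2 | intermediate
13 | zwitterion with N-tert-butylnitrilium at benzodioxole C5 and aryl anion at C4 | CC1(C)Oc2ccc(C#[N+]C(C)(C)C)[c-]c2O1 | intermediate
14 | zwitterion with N-tert-butylnitrilium at benzodioxole C5 and (3-bromo-4-methoxyphenyl)methanolate at C4 (racemic) | CC1(C)Oc2ccc(C#[N+]C(C)(C)C)c(C([O-])c3ccc(OC)c(Br)c3)c2O1 | intermediate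
15 | racemic (Z)-N-tert-butyl-3-(3-bromo-4-methoxyphenyl)-4,5-(isopropylidenedioxy)-1,3-dihydroisobenzofuran-1-imine | CC(C)(C)/N=C1\OC(c2ccc(OC)c(Br)c2)c2c1ccc1OC(C)(C)Oc12 | intermediate
16 | racemic 3-(3-bromo-4-methoxyphenyl)-4,5-(isopropylidenedioxy)isobenzofuran-1(3H)-one | O=C1OC(c2ccc(OC)c(Br)c2)c2c1ccc1OC(C)(C)Oc12 | intermediate
17 | racemic 3-(3-bromo-4-methoxyphenyl)-4,5-dihydroxyisobenzofuran-1(3H)-one | O=C1OC(c2ccc(OC)c(Br)c2)c2c(O)c(O)ccc21 | intermediate
18 | 2-(3-bromo-4-methoxybenzyl)-3,4-dihydroxybenzoic acid | OC(=O)c1ccc(O)c(O)c1Cc1ccc(OC)c(Br)c1 | intermediate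
19 | 5-bromo-2-(3-bromo-4-methoxybenzyl)-3,4-dihydroxybenzoic acid | OC(=O)c1cc(Br)c(O)c(O)c1Cc1ccc(OC)c(Br)c1 | intermediate
20 | 5-bromo-2-(3-bromo-4-hydroxybenzyl)-3,4-dihydroxybenzoic acid | OC(=O)c1cc(Br)c(O)c(O)c1Cc1ccc(O)c(Br)c1 | intermediate
21 | 6-bromo-3-(3-bromo-4-hydroxybenzyl)-4-(hydroxymethyl)benzene-1,2-diol | OCc1cc(Br)c(O)c(O)c1Cc1ccc(O)c(Br)c1 | target

**Count**
Total steps: 10. Longest linear sequence: 10 steps (1 to 21). Compounds 10 and 11 are purchased.

**Steps most likely to fail**

Step 5. The aldehyde may intercept the aryl anion inefficiently, through premature protonation of the zwitterion or its addition to a second aryne. Part of the isocyanide addition could also leak to C2.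
The fallback builds the same lactone by directed ortho-metalation. It sets out from aldehyde 11 and returns to the route at 17.
- Commercial methyl 3,4-dihydroxybenzoate is ketalised (Me2C(OMe)2, p-TsOH) to methyl 2,2-dimethyl-1,3-benzodioxole-5-carboxylate F1.
- AlMe3-mediated aminolysis with Et2NH gives N,N-diethyl-2,2-dimethyl-1,3-benzodioxole-5-carboxamide F2.
- s-BuLi/TMEDA (THF, −78 °C) deprotonates the site flanked by the amide and the dioxole oxygen to give the 4-lithio amide F3.
- Addition of F3 to 11 at −78 °C, which is faster than bromine–lithium exchange, gives the racemic hydroxy amide F4.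
- The aqueous TFA of step 6 lactonises F4 and removes the ketal to give 17.

Step 8. Site control may be lost during bromination. Possible processes are attack on ring B next to the methoxy group, ipso attack at C1 with decarboxylation, and oxidation of the catechol.
The fallback moves the bromination forward to the lactone. There the carboxyl is tied up as an ester and ring B carries an acyloxy-substituted, less activating carbon. It sets out from 17 and returns at 19.
- Br2 in AcOH converts 17 into racemic 6-bromo-3-(3-bromo-4-methoxyphenyl)-4,5-dihydroxyisobenzofuran-1(3H)-one F5.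
- Et3SiH/TFA then opens the lactone reductively to 19.

Step 10. The new benzylic C–O bond lies para to the C4 oxygen and may ionise through a quinone methide, leading to deoxygenation or oligomerisation. Poorly soluble borates could also slow the reduction.
The fallback masks the phenols as electron-withdrawing acetates before the reduction. It sets out from 20 and returns at 21.
- Ac2O/pyridine followed by aqueous work-up gives 3,4-diacetoxy-2-(4-acetoxy-3-bromobenzyl)-5-bromobenzoic acid F6.
- BH3·THF at 0 °C reduces only the acid, giving 3,4-diacetoxy-2-(4-acetoxy-3-bromobenzyl)-5-bromobenzyl alcohol F7.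
- LiOH in THF/H2O at 0 °C under argon, with acidification to pH 6, releases 21.

**Further compounds**
F1 | step 5 | methyl 2,2-dimethyl-1,3-benzodioxole-5-carboxylate | COC(=O)c1ccc2OC(C)(C)Oc2c1
F2 | step 5 | N,N-diethyl-2,2-dimethyl-1,3-benzodioxole-5-carboxamide | CCN(CC)C(=O)c1ccc2OC(C)(C)Oc2c1
F3 | step 5 | N,N-diethyl-4-lithio-2,2-dimethyl-1,3-benzodioxole-5-carboxamide | CCN(CC)C(=O)c1ccc2OC(C)(C)Oc2c1[Li]
F4 | step 5 | racemic 4-[(3-bromo-4-methoxyphenyl)(hydroxy)methyl]-N,N-diethyl-2,2-dimethyl-1,3-benzodioxole-5-carboxamide | CCN(CC)C(=O)c1ccc2OC(C)(C)Oc2c1C(O)c1ccc(OC)c(Br)c1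
F5 | step 8 | racemic 6-bromo-3-(3-bromo-4-methoxyphenyl)-4,5-dihydroxyisobenzofuran-1(3H)-one | O=C1OC(c2ccc(OC)c(Br)c2)c2c(O)c(O)c(Br)cc21
F6 | step 10 | 3,4-diacetoxy-2-(4-acetoxy-3-bromobenzyl)-5-bromobenzoic acid | OC(=O)c1cc(Br)c(OC(C)=O)c(OC(C)=O)c1Cc1ccc(OC(C)=O)c(Br)c1
F7 | step 10 | 3,4-diacetoxy-2-(4-acetoxy-3-bromobenzyl)-5-bromobenzyl alcohol | OCc1cc(Br)c(OC(C)=O)c(OC(C)=O)c1Cc1ccc(OC(C)=O)c(Br)c1
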